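**Retrosynthetic overview**
- The target 20 is the tetra-MOM ether 19 after acid removal of four MOM groups; rings A and B are bought as arenes (5-fluororesorcinol, resorcinol), and ring C is the only ring that is made.
- Ring C is closed in one operation from enol silane 10 and aldehyde 16: C3–C2 by a catalytic enantioselective Mukaiyama aldol, then O1–C8a by fluoride-relayed SNAr of the aldolate oxygen on the fluorine-bearing ring carbon.
- Enabling feature: the C4 carbonyl is α to C3 (so C3 can be an enol silane) and conjugated through C4a with C8a of ring A, so F–C8a=C4a–C4=O is a vinylogous acyl fluoride, the benzo analogue of a 1-alkoxy-3-silyloxybutadiene.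
- All three prenyl groups, the acetyl group and the formyl group are placed by MOM-directed ortho-lithiation of the two arenes.

Key step: step 9

Assumption: the (R)-tryptophan-derived oxazaborolidinone is taken to leave the Si face of the boron-bound aldehyde open; if the opposite sense is found, the catalyst from (S)-tryptophan is used in the same way.

**Route**

Step 1
Reactants: 1 5-fluorobenzene-1,3-diol
Product: 2 1-fluoro-3,5-bis(methoxymethoxy)benzene
Conditions: MOMCl, iPr2NEt, CH2Cl2, 0 °C → rt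
Reagents that add atoms: chloromethyl methyl ether (MOMCl), COCCl
Why: O-alkylation of both phenols gives MOM ethers, which serve as ortho-directing groups for the lithiations and are removable by acid at the end.

Step 2
Reactants: 2 1-fluoro-3,5-bis(methoxymethoxy)benzene
Product: 4 5-fluoro-1,3-bis(methoxymethoxy)-2-(3-methylbut-2-en-1-yl)benzene, via aryllithium 3 (not isolated)
Conditions: n-BuLi, Et2O, 0 °C; then CuBr·SMe2 (5 mol%), prenyl bromide, −40 → 0 °C
Reagents that add atoms: prenyl bromide (1-bromo-3-methylbut-2-ene), CC(C)=CCBr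
Why: Directed ortho-metalation, in which the butyllithium is bound by both MOM ethers in the weakly coordinating ether and should remove the ring proton between them, followed by copper-catalysed SN2 alkylation at the primary carbon of prenyl bromide.

Step 3
Reactants: 4 5-fluoro-1,3-bis(methoxymethoxy)-2-(3-methylbut-2-en-1-yl)benzene
Product: 6 1-fluoro-3,5-bis(methoxymethoxy)-2,4-bis(3-methylbut-2-en-1-yl)benzene, via aryllithium 5 (not isolated)
Conditions: n-BuLi, THF, −78 °C; then CuBr·SMe2 (5 mol%), prenyl bromide, −78 → −40 °C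
Reagents that add atoms: prenyl bromide (1-bromo-3-methylbut-2-ene), CC(C)=CCBr
Why: Directed ortho-metalation at one of the two equivalent positions flanked by fluorine and a MOM ether, held at −78 °C so that the ortho-fluoroaryllithium does not lose LiF, then SN2 alkylation with prenyl bromide.

Step 4
Reactants: 6 1-fluoro-3,5-bis(methoxymethoxy)-2,4-bis(3-methylbut-2-en-1-yl)benzene
Product: 8 1-[2-fluoro-4,6-bis(methoxymethoxy)-3,5-bis(3-methylbut-2-en-1-yl)phenyl]ethan-1-one, via aryllithium 7 (not isolated)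
Conditions: n-BuLi, THF, −78 °C; then MeC(O)N(OMe)Me, −78 → −20 °C; H2O
Reagents that add atoms: N-methoxy-N-methylacetamide, CON(C)C(C)=O
Why: Directed ortho-metalation of the last ring C–H (between F and OMOM) and acylation of the aryllithium by the Weinreb amide, whose chelated tetrahedral adduct stops at the ketone.

Step 5
Reactants: 8 1-[2-fluoro-4,6-bis(methoxymethoxy)-3,5-bis(3-methylbut-2-en-1-yl)phenyl]ethan-1-one
Product: 10 ({1-[2-fluoro-4,6-bis(methoxymethoxy)-3,5-bis(3-methylbut-2-en-1-yl)phenyl]ethenyl}oxy)trimethylsilane, via lithium enolate 9 (not isolated)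
Conditions: LiN(iPr)2, THF, −78 °C; then Me3SiCl, −78 → 0 °C; pentane, filtration, used crude
Reagents that add atoms: chlorotrimethylsilane, C[Si](C)(C)Cl
Why: Kinetic deprotonation of the only enolisable position (the acetyl methyl) and O-silylation of the lithium enolate give the silyl enol ether.

Step 6
Reactants: 11 benzene-1,3-diol (resorcinol)
Product: 12 1,3-bis(methoxymethoxy)benzene
Conditions: MOMCl, iPr2NEt, CH2Cl2, 0 °C → rt
Reagents that add atoms: chloromethyl methyl ether (MOMCl), COCCl
Why: O-alkylation of both phenols to MOM ethers, as in step 1.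

Step 7
Reactants: 12 1,3-bis(methoxymethoxy)benzene
Product: 14 1,3-bis(methoxymethoxy)-2-(3-methylbut-2-en-1-yl)benzene, via aryllithium 13 (not isolated)
Conditions: n-BuLi, THF, 0 °C; then CuBr·SMe2 (5 mol%), prenyl bromide, −40 → 0 °C
Reagents that add atoms: prenyl bromide (1-bromo-3-methylbut-2-ene), CC(C)=CCBr
Why: Directed ortho-metalation between the two MOM ethers and copper-catalysed SN2 alkylation with prenyl bromide.

Step 8
Reactants: 14 1,3-bis(methoxymethoxy)-2-(3-methylbut-2-en-1-yl)benzene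
Product: 16 2,4-bis(methoxymethoxy)-3-(3-methylbut-2-en-1-yl)benzaldehyde, via aryllithium 15 (not isolated)
Conditions: n-BuLi, TMEDA, THF, −20 → 0 °C; then DMF, −78 °C → rt; H2O
Reagents that add atoms: N,N-dimethylformamide, CN(C)C=O
Why: Second directed ortho-metalation, now ortho to one MOM ether (the two open sites are equivalent), and formylation of the aryllithium with DMF.

Step 9
Reactants: 10 ({1-[2-fluoro-4,6-bis(methoxymethoxy)-3,5-bis(3-methylbut-2-en-1-yl)phenyl]ethenyl}oxy)trimethylsilane; 16 2,4-bis(methoxymethoxy)-3-(3-methylbut-2-en-1-yl)benzaldehyde (slight excess)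
Product: 19 (2S)-2-[2,4-bis(methoxymethoxy)-3-(3-methylbut-2-en-1-yl)phenyl]-5,7-bis(methoxymethoxy)-6,8-bis(3-methylbut-2-en-1-yl)-2,3-dihydro-4H-chromen-4-one, via silyl aldol 17 (not isolated), via aldolate 18 (not isolated)
Conditions: (R)-2-butyl-4-(1H-indol-3-ylmethyl)-3-tosyl-1,3,2-oxazaborolidin-5-one (20 mol%), EtCN, −78 °C; then [(Me2N)3S][Me3SiF2] (40 mol%), THF, −78 → −20 °C; AcOH quench at −20 °C
Reagents that add atoms: none
Why: Proposed new method: a chiral boron Lewis acid Mukaiyama aldol of enol silane 10 with aldehyde 16 (open transition state, silyl transfer to the aldolate oxygen) forms the C3–C2 bond and gives silyl ether 17, and substoichiometric difluorotrimethylsilicate then cleaves the O–Si bond so that alkoxide 18 adds to the fluorine-bearing carbon C8a and expels fluoride, which recombines with Me3SiF and carries the chain; the closest known reaction types are the Mukaiyama aldol–dihydropyranone annulation of 1-alkoxy-3-silyloxybutadienes, of which this is the benzo-fused version with C–F in place of the enol ether carbon, and alkoxide SNAr ring closures onto 2-fluoroaryl ketones. Ring C closes by a 6-endo-trig addition–elimination in which the C8a=C4a bond of ring A, conjugated to the C4 carbonyl, behaves as a β-fluoroenone and the Meisenheimer intermediate is an enolate. C2 is set in the aldol stage by the catalyst, whose indole shields one face of the boron-bound aldehyde so that the enol silane adds to the Si face, and the C2–O bond is not broken afterwards. The step needs ring closure to outrun retro-aldol cleavage and E1cB dehydration of the aldolate, which the low temperature, the low stationary concentration of 18 and the cold acetic acid quench are meant to secure, and it needs attack at C8a and not at the other ortho carbon C5, which the far better leaving-group ability of fluoride over a MOM-oxy group secures.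

Step 10
Reactants: 19 (2S)-2-[2,4-bis(methoxymethoxy)-3-(3-methylbut-2-en-1-yl)phenyl]-5,7-bis(methoxymethoxy)-6,8-bis(3-methylbut-2-en-1-yl)-2,3-dihydro-4H-chromen-4-one
Product: 20 (2S)-2-[2,4-dihydroxy-3-(3-methylbut-2-en-1-yl)phenyl]-5,7-dihydroxy-6,8-bis(3-methylbut-2-en-1-yl)-2,3-dihydro-4H-chromen-4-one
Conditions: HCl (3 M aq), MeOH, 40 °C
Reagents that add atoms: none
Why: Acid-catalysed acetal exchange with methanol removes the four MOM ethers as dimethoxymethane without touching C2 or the prenyl groups, so the (2S) configuration from step 9 should be kept.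

**Compound list**

1 | 5-fluorobenzene-1,3-diol (5-fluororesorcinol) | Oc1cc(O)cc(F)c1 | starting material
2 | 1-fluoro-3,5-bis(methoxymethoxy)benzene | COCOc1cc(F)cc(OCOC)c1 | intermediate
3 | [4-fluoro-2,6-bis(methoxymethoxy)phenyl]lithium (not isolated) | [Li]c1c(OCOC)cc(F)cc1OCOC | intermediate
4 | 5-fluoro-1,3-bis(methoxymethoxy)-2-(3-methylbut-2-en-1-yl)benzene | COCOc1cc(F)cc(OCOC)c1CC=C(C)C | intermediate
5 | [6-fluoro-2,4-bis(methoxymethoxy)-3-(3-methylbut-2-en-1-yl)phenyl]lithium (not isolated) | [Li]c1c(F)cc(OCOC)c(CC=C(C)C)c1OCOC | intermediate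
6 | 1-fluoro-3,5-bis(methoxymethoxy)-2,4-bis(3-methylbut-2-en-1-yl)benzene | CC(C)=CCc1c(F)cc(OCOC)c(CC=C(C)C)c1OCOC | intermediate
7 | [2-fluoro-4,6-bis(methoxymethoxy)-3,5-bis(3-methylbut-2-en-1-yl)phenyl]lithium (not isolated) | [Li]c1c(F)c(CC=C(C)C)c(OCOC)c(CC=C(C)C)c1OCOC | intermediate
8 | 1-[2-fluoro-4,6-bis(methoxymethoxy)-3,5-bis(3-methylbut-2-en-1-yl)phenyl]ethan-1-one | CC(=O)c1c(F)c(CC=C(C)C)c(OCOC)c(CC=C(C)C)c1OCOC | intermediate
9 | lithium 1-[2-fluoro-4,6-bis(methoxymethoxy)-3,5-bis(3-methylbut-2-en-1-yl)phenyl]ethen-1-olate (not isolated) | [Li]OC(=C)c1c(F)c(CC=C(C)C)c(OCOC)c(CC=C(C)C)c1OCOC | intermediate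
10 | ({1-[2-fluoro-4,6-bis(methoxymethoxy)-3,5-bis(3-methylbut-2-en-1-yl)phenyl]ethenyl}oxy)trimethylsilane | C=C(O[Si](C)(C)C)c1c(F)c(CC=C(C)C)c(OCOC)c(CC=C(C)C)c1OCOC | intermediate
11 | benzene-1,3-diol (resorcinol) | Oc1cccc(O)c1 | starting material
12 | 1,3-bis(methoxymethoxy)benzene | COCOc1cccc(OCOC)c1 | intermediate
13 | [2,6-bis(methoxymethoxy)phenyl]lithium (not isolated) | [Li]c1c(OCOC)cccc1OCOC | intermediate
14 | 1,3-bis(methoxymethoxy)-2-(3-methylbut-2-en-1-yl)benzene | COCOc1cccc(OCOC)c1CC=C(C)C | intermediate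
15 | [2,4-bis(methoxymethoxy)-3-(3-methylbut-2-en-1-yl)phenyl]lithium (not isolated) | [Li]c1ccc(OCOC)c(CC=C(C)C)c1OCOC | intermediate
16 | 2,4-bis(methoxymethoxy)-3-(3-methylbut-2-en-1-yl)benzaldehyde | O=Cc1ccc(OCOC)c(CC=C(C)C)c1OCOC | intermediate
17 | (3S)-3-[2,4-bis(methoxymethoxy)-3-(3-methylbut-2-en-1-yl)phenyl]-1-[2-fluoro-4,6-bis(methoxymethoxy)-3,5-bis(3-methylbut-2-en-1-yl)phenyl]-3-[(trimethylsilyl)oxy]propan-1-one (not isolated) | C[Si](C)(C)O[C@@H](CC(=O)c1c(F)c(CC=C(C)C)c(OCOC)c(CC=C(C)C)c1OCOC)c1ccc(OCOC)c(CC=C(C)C)c1OCOC | intermediate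
18 | tris(dimethylamino)sulfonium (1S)-1-[2,4-bis(methoxymethoxy)-3-(3-methylbut-2-en-1-yl)phenyl]-3-[2-fluoro-4,6-bis(methoxymethoxy)-3,5-bis(3-methylbut-2-en-1-yl)phenyl]-3-oxopropan-1-olate (not isolated) | [O-][C@@H](CC(=O)c1c(F)c(CC=C(C)C)c(OCOC)c(CC=C(C)C)c1OCOC)c1ccc(OCOC)c(CC=C(C)C)c1OCOC.CN(C)[S+](N(C)C)N(C)C | intermediate
19 | (2S)-2-[2,4-bis(methoxymethoxy)-3-(3-methylbut-2-en-1-yl)phenyl]-5,7-bis(methoxymethoxy)-6,8-bis(3-methylbut-2-en-1-yl)-2,3-dihydro-4H-chromen-4-one | CC(C)=CCc1c(OCOC)ccc([C@@H]2CC(=O)c3c(OCOC)c(CC=C(C)C)c(OCOC)c(CC=C(C)C)c3O2)c1OCOC | intermediate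
20 | (2S)-2-[2,4-dihydroxy-3-(3-methylbut-2-en-1-yl)phenyl]-5,7-dihydroxy-6,8-bis(3-methylbut-2-en-1-yl)-2,3-dihydro-4H-chromen-4-one | CC(C)=CCc1c(O)ccc([C@@H]2CC(=O)c3c(O)c(CC=C(C)C)c(O)c(CC=C(C)C)c3O2)c1O | target

**Count**

Total steps: 10. Longest linear sequence: 7 steps (steps 1, 2, 3, 4, 5, 9, 10).

**Steps most likely to fail**

1. Step 9 (Proposed new method). The free aldolate may undergo retro-aldol cleavage and unselective re-addition before it closes the ring, which would erode the enantiomeric purity. The fluoride or alkoxide may also open the product by enolisation at C3 and β-elimination of the ring oxygen, and the SNAr may be slow on the hindered ring. The fallback sets out from ketone 8 and aldehyde 16 and comes back at 19. Ketone 8 is deprotonated with LiN(iPr)2 in THF at −78 °C, aldehyde 16 is added and the mixture is quenched cold to give the racemic aldol 3-[2,4-bis(methoxymethoxy)-3-(3-methylbut-2-en-1-yl)phenyl]-1-[2-fluoro-4,6-bis(methoxymethoxy)-3,5-bis(3-methylbut-2-en-1-yl)phenyl]-3-hydroxypropan-1-one F1. Dess–Martin periodinane in CH2Cl2 oxidises it to the 1,3-diketone 1-[2,4-bis(methoxymethoxy)-3-(3-methylbut-2-en-1-yl)phenyl]-3-[2-fluoro-4,6-bis(methoxymethoxy)-3,5-bis(3-methylbut-2-en-1-yl)phenyl]propane-1,3-dione F2. K2CO3 in DMF closes the pyranone ring by SNAr of the enol oxygen to give the flavone 2-[2,4-bis(methoxymethoxy)-3-(3-methylbut-2-en-1-yl)phenyl]-5,7-bis(methoxymethoxy)-6,8-bis(3-methylbut-2-en-1-yl)-4H-chromen-4-one F3. A copper hydride asymmetric conjugate reduction, a reaction type shown on chromones (Cu(OAc)2, DTBM-SEGPHOS in the antipode that gives 2S, (EtO)2MeSiH, t-BuOH, toluene), then sets C2 without touching the prenyl groups and gives 19.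

2. Step 10. Acid may cyclise the prenyl groups onto the neighbouring phenols to give chromans, and reversible C2–O1 heterolysis, assisted by the electron-rich 2',4'-dioxygenated ring B, may erode the configuration at C2. The fallback sets out from 19 and comes back at 20. The MOM ethers are exchanged for silyl ethers under non-protic conditions (Me3SiOTf, 2,2'-bipyridyl, MeCN, 0 °C) to give (2S)-2-[2,4-bis(trimethylsilyloxy)-3-(3-methylbut-2-en-1-yl)phenyl]-5,7-bis(trimethylsilyloxy)-6,8-bis(3-methylbut-2-en-1-yl)-2,3-dihydro-4H-chromen-4-one F6. Water at room temperature then hydrolyses the aryl silyl ethers at near-neutral pH to give 20.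

3. Step 2. The butyllithium may remove a proton next to fluorine instead of the one between the MOM ethers, and that aryllithium would lose LiF to an aryne. The fallback sets out from 1 and comes back at 4. Iodination of 1 with I2 and NaHCO3 in water, which for resorcinols goes to the position between the hydroxyls, gives 5-fluoro-2-iodobenzene-1,3-diol F4. MOMCl and iPr2NEt give 5-fluoro-2-iodo-1,3-bis(methoxymethoxy)benzene F5. Iodine–lithium exchange with n-BuLi in THF at −78 °C gives aryllithium 3 at a fixed position, and prenyl bromide with CuBr·SMe2 as in step 2 gives 4.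

**Further compounds**

F1 | step 9 | 3-[2,4-bis(methoxymethoxy)-3-(3-methylbut-2-en-1-yl)phenyl]-1-[2-fluoro-4,6-bis(methoxymethoxy)-3,5-bis(3-methylbut-2-en-1-yl)phenyl]-3-hydroxypropan-1-one (racemic) | OC(CC(=O)c1c(F)c(CC=C(C)C)c(OCOC)c(CC=C(C)C)c1OCOC)c1ccc(OCOC)c(CC=C(C)C)c1OCOC
F2 | step 9 | 1-[2,4-bis(methoxymethoxy)-3-(3-methylbut-2-en-1-yl)phenyl]-3-[2-fluoro-4,6-bis(methoxymethoxy)-3,5-bis(3-methylbut-2-en-1-yl)phenyl]propane-1,3-dione | O=C(CC(=O)c1c(F)c(CC=C(C)C)c(OCOC)c(CC=C(C)C)c1OCOC)c1ccc(OCOC)c(CC=C(C)C)c1OCOC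
F3 | step 9 | 2-[2,4-bis(methoxymethoxy)-3-(3-methylbut-2-en-1-yl)phenyl]-5,7-bis(methoxymethoxy)-6,8-bis(3-methylbut-2-en-1-yl)-4H-chromen-4-one | CC(C)=CCc1c(OCOC)ccc(-c2cc(=O)c3c(OCOC)c(CC=C(C)C)c(OCOC)c(CC=C(C)C)c3o2)c1OCOC
F4 | step 2 | 5-fluoro-2-iodobenzene-1,3-diol | Oc1cc(F)cc(O)c1I
F5 | step 2 | 5-fluoro-2-iodo-1,3-bis(methoxymethoxy)benzene | COCOc1cc(F)cc(OCOC)c1I
F6 | step 10 | (2S)-2-[2,4-bis(trimethylsilyloxy)-3-(3-methylbut-2-en-1-yl)phenyl]-5,7-bis(trimethylsilyloxy)-6,8-bis(3-methylbut-2-en-1-yl)-2,3-dihydro-4H-chromen-4-one | CC(C)=CCc1c(O[Si](C)(C)C)ccc([C@@H]2CC(=O)c3c(O[Si](C)(C)C)c(CC=C(C)C)c(O[Si](C)(C)C)c(CC=C(C)C)c3O2)c1O[Si](C)(C)C
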